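**Retrosynthetic overview** (chromanone numbering O1, C2, C3, C4, C4a, C5–C8, C8a; ring A = benzene ring, ring B = pyranone ring)
- Target, (R)-2-[(Z)-heptadec-12-enyl]-5,8-dihydroxychroman-4-one ⇐ BCl3 debenzylation of O5/O8 ⇐ enantioselective CuH 1,4-reduction of the 2-alkylchromone, which sets C2.
- Key disconnection: ring B of the chromone is closed at O1–C2 in a Cp*Rh-catalysed annulation of a salicylaldehyde (formyl carbon = C4) with a β-keto sulfoxonium ylide (C3, C2 and the C17 chain). C3–C4 forms first, then dehydrative O1–C2 closure; ring A is bought and ring B is the only ring formed.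
- Enabling feature: the free phenolic O1–H on C8a of ring A, ortho (across C4a) to C4. It chelates rhodium onto the formyl C–H and then lies 1,5 to the C2 carbonyl of the C4–C3–C2 1,3-dione; O5 and O8 (the C5/C8 hydroquinone oxygens) are benzyl ethers, so only O1 can close.
- Fragments: the salicylaldehyde comes from 2,5-dihydroxybenzaldehyde (benzylation; Baeyer–Villiger/Dakin exchange of CHO for O1–H; magnesium-phenoxide ortho-formylation placing C4 between O1 and O5). The ylide comes from 12-bromododecanoic acid and hex-1-yne (acetylide alkylation, esterification, Lindlar reduction to the Z-alkene, ylide acylation).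

Key step: step 8

Assumption: the (S)-DTBM-SEGPHOS-ligated copper hydride of step 9 is taken to attack the Si face of C2 of the chromone, which gives 2R; should a model 2-alkylchromone show the opposite sense, the (R)-ligand is used.

Step 1
Reactants: 1 2,5-dihydroxybenzaldehyde
Product: 2 2,5-bis(benzyloxy)benzaldehyde
Conditions: BnBr (2.4 equiv), K2CO3 (3 equiv), DMF, 60 °C
Reagents that add atoms: benzyl bromide, BrCc1ccccc1
Why: Williamson etherification of both phenoxides under K2CO3 leaves the aldehyde untouched and forms no stereocentre.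

Step 2
Reactants: 2 2,5-bis(benzyloxy)benzaldehyde
Product: 4 2,5-bis(benzyloxy)phenol, via aryl formate 3 (not isolated)
Conditions: mCPBA, CH2Cl2, 0 °C to rt; then K2CO3 (cat.), MeOH, rt
Reagents that add atoms: mCPBA (3-chloroperoxybenzoic acid), OOC(=O)c1cccc(Cl)c1
Why: Baeyer–Villiger (Dakin-type) oxidation, in which the electron-rich aryl group migrates to give formate 3, whose methanolysis should unveil the phenol that becomes O1; the benzyl ethers are inert to the peracid.

Step 3
Reactants: 4 2,5-bis(benzyloxy)phenol
Product: 6 3,6-bis(benzyloxy)-2-hydroxybenzaldehyde, via salicyl alcohol 5 (not isolated)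
Conditions: MgCl2 (2 equiv), Et3N (4 equiv), (CH2O)n (6 equiv), MeCN, reflux; then 1 M HCl
Reagents that add atoms: paraformaldehyde (as formaldehyde), C=O
Why: Casnati–Skattebøl magnesium-phenoxide ortho-formylation, in which the magnesium phenoxide delivers formaldehyde only to the single free ortho position (between O1 and the benzyloxy group) and salicyl alcohol 5 is oxidised in the flask by hydride transfer to a second formaldehyde, so that C4 is installed regiospecifically.

Step 4
Reactants: 7 12-bromododecanoic acid; 8 hex-1-yne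
Product: 10 octadec-13-ynoic acid, via hex-1-ynyllithium 9 (not isolated)
Conditions: 8 (2.5 equiv), n-BuLi (2.4 equiv), THF, −78 to 0 °C; then 7, DMPU, 0 °C to rt; then 1 M HCl
Reagents that add atoms: none
Why: SN2 alkylation of a lithium acetylide by a primary bromide in THF/DMPU, with one equivalent of 9 spent on deprotonating the acid, whose carboxylate does not interfere.

Step 5
Reactants: 10 octadec-13-ynoic acid
Product: 11 methyl octadec-13-ynoate
Conditions: MeOH, H2SO4 (cat.), reflux
Reagents that add atoms: methanol, CO
Why: Fischer esterification, which leaves the internal alkyne untouched.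

Step 6
Reactants: 11 methyl octadec-13-ynoate
Product: 12 methyl (Z)-octadec-13-enoate
Conditions: H2 (1 atm), 5% Pd/CaCO3 poisoned with Pb(OAc)2 (Lindlar catalyst), quinoline, EtOAc, rt
Reagents that add atoms: none
Why: Lindlar semi-hydrogenation, in which syn delivery of H2 on the poisoned palladium surface should give the Z-alkene and stop at the alkene stage.

Step 7
Reactants: 12 methyl (Z)-octadec-13-enoate
Product: 13 dimethylsulfoxonium (Z)-2-oxononadec-14-enylide
Conditions: Me3S(O)I (3 equiv), KOt-Bu (3 equiv), THF, reflux; then 12, rt to reflux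
Reagents that add atoms: trimethylsulfoxonium iodide, C[S+](C)(C)=O.[I-]
Why: Acylation of dimethylsulfoxonium methylide by the methyl ester (Corey–Chaykovsky ylide chemistry) followed by deprotonation should give the stabilised β-keto sulfoxonium ylide, the isolated Z-alkene being inert to the ylide.

Step 8
Reactants: 6 3,6-bis(benzyloxy)-2-hydroxybenzaldehyde; 13 dimethylsulfoxonium (Z)-2-oxononadec-14-enylide
Product: 15 5,8-bis(benzyloxy)-2-[(Z)-heptadec-12-en-1-yl]-4H-chromen-4-one, via 1,3-diketone 14 (not isolated)
Conditions: [Cp*RhCl2]2 (4 mol %), AgSbF6 (16 mol %), PivOH (1 equiv), ClCH2CH2Cl, 80 °C; then TsOH·H2O (0.2 equiv), 80 °C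
Reagents that add atoms: none
Why: Chloride abstraction by AgSbF6 gives a cationic Cp*Rh catalyst of trivalent rhodium that binds the O1 phenoxide of 6 and cleaves the neighbouring formyl C–H by concerted metalation–deprotonation to a five-membered acyl rhodacycle; ylide 13 then coordinates, loses DMSO to a rhodium carbene, and migratory insertion of the acyl group followed by protodemetalation gives the 1,3-diketone 14 with the new C3–C4 bond. O1 then adds to the C2 carbonyl of 14 and acid-promoted loss of water closes ring B as the vinylogous ester, which forms the O1–C2 bond. The closest known reaction type is the Cp*Rh-catalysed C–H acylmethylation/annulation of salicylaldehydes with sulfoxonium ylides (or α-diazo ketones) to 2-substituted chromones. Ring B is closed by a 6-exo-trig addition of O1 to the C2 ketone (6-endo on its enol form) followed by dehydration, and ring A is not touched. No stereocentre is formed, C2 being left trigonal on purpose so that step 9 can set it by reagent control. The step needs formyl C–H over aryl C–H activation, secured by the five-membered O1 chelate, and closure through O1 and not O5, secured because O5 and O8 are benzyl ethers and O1 is the only free phenol; the remote Z-alkene and the benzyl ethers should be inert to the redox-neutral catalyst.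

Step 9
Reactants: 15 5,8-bis(benzyloxy)-2-[(Z)-heptadec-12-en-1-yl]-4H-chromen-4-one
Product: 17 (R)-5,8-bis(benzyloxy)-2-[(Z)-heptadec-12-en-1-yl]chroman-4-one, via silyl enol ether 16 (not isolated)
Conditions: Cu(OAc)2·H2O (3 mol %), (S)-DTBM-SEGPHOS (3.3 mol %), (EtO)2MeSiH (1.5 equiv), toluene, 0 °C to rt; then 1 M HCl, THF
Reagents that add atoms: none
Why: Asymmetric conjugate reduction with ligated copper hydride, in which CuH adds hydride to C2 of the vinylogous ester from the Si face selected by the axially chiral bisphosphine (this sets the R configuration) and the copper enolate is silylated to 16, which masks C4 against over-reduction before mild acid hydrolysis; the isolated Z-alkene and the benzyl ethers are inert to CuH.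

Step 10
Reactants: 17 (R)-5,8-bis(benzyloxy)-2-[(Z)-heptadec-12-en-1-yl]chroman-4-one
Product: 18 (R)-2-[(Z)-heptadec-12-en-1-yl]-5,8-dihydroxychroman-4-one
Conditions: BCl3 (6 equiv), pentamethylbenzene (6 equiv), CH2Cl2, −78 °C, Ar; then H2O
Reagents that add atoms: none
Why: Lewis-acid debenzylation with BCl3 and pentamethylbenzene as a non-basic benzyl-cation scavenger (Friedel–Crafts trapping) at −78 °C should remove both aryl benzyl ethers without touching the Z-alkene, the ketone or the C2 stereocentre.

**Compound list**
1 | 2,5-dihydroxybenzaldehyde | O=Cc1cc(O)ccc1O | starting material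
2 | 2,5-bis(benzyloxy)benzaldehyde | O=Cc1cc(OCc2ccccc2)ccc1OCc1ccccc1 | intermediate
3 | 2,5-bis(benzyloxy)phenyl formate | O=COc1cc(OCc2ccccc2)ccc1OCc1ccccc1 | intermediate
4 | 2,5-bis(benzyloxy)phenol | Oc1cc(OCc2ccccc2)ccc1OCc1ccccc1 | intermediate
5 | 3,6-bis(benzyloxy)-2-(hydroxymethyl)phenol (formed as its magnesium salt) | OCc1c(O)c(OCc2ccccc2)ccc1OCc1ccccc1 | intermediate
6 | 3,6-bis(benzyloxy)-2-hydroxybenzaldehyde | O=Cc1c(O)c(OCc2ccccc2)ccc1OCc1ccccc1 | intermediate
7 | 12-bromododecanoic acid | OC(=O)CCCCCCCCCCCBr | starting material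
8 | hex-1-yne | C#CCCCC | starting material
9 | hex-1-ynyllithium | [Li]C#CCCCC | intermediate
10 | octadec-13-ynoic acid | CCCCC#CCCCCCCCCCCCC(=O)O | intermediate
11 | methyl octadec-13-ynoate | CCCCC#CCCCCCCCCCCCC(=O)OC | intermediate
12 | methyl (Z)-octadec-13-enoate | CCCC/C=C\CCCCCCCCCCCC(=O)OC | intermediate
13 | dimethylsulfoxonium (Z)-2-oxononadec-14-enylide | CCCC/C=C\CCCCCCCCCCCC(=O)C=S(C)(C)=O | intermediate
14 | (Z)-1-[3,6-bis(benzyloxy)-2-hydroxyphenyl]icos-15-ene-1,3-dione | CCCC/C=C\CCCCCCCCCCCC(=O)CC(=O)c1c(O)c(OCc2ccccc2)ccc1OCc1ccccc1 | intermediate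
15 | 5,8-bis(benzyloxy)-2-[(Z)-heptadec-12-en-1-yl]-4H-chromen-4-one | CCCC/C=C\CCCCCCCCCCCC1=CC(=O)c2c(OCc3ccccc3)ccc(OCc3ccccc3)c2O1 | intermediate
16 | (R)-5,8-bis(benzyloxy)-4-{[diethoxy(methyl)silyl]oxy}-2-[(Z)-heptadec-12-en-1-yl]-2H-chromene | CCCC/C=C\CCCCCCCCCCC[C@@H]1C=C(O[Si](C)(OCC)OCC)c2c(OCc3ccccc3)ccc(OCc3ccccc3)c2O1 | intermediate
17 | (R)-5,8-bis(benzyloxy)-2-[(Z)-heptadec-12-en-1-yl]chroman-4-one | CCCC/C=C\CCCCCCCCCCC[C@@H]1CC(=O)c2c(OCc3ccccc3)ccc(OCc3ccccc3)c2O1 | intermediate
18 | (R)-2-[(Z)-heptadec-12-en-1-yl]-5,8-dihydroxychroman-4-one | CCCC/C=C\CCCCCCCCCCC[C@@H]1CC(=O)c2c(O)ccc(O)c2O1 | target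

**Step count and risks**
Total step count: 10. Longest linear sequence: 7 steps (steps 4 to 10).

Steps most likely to fail:

1. Step 8. What may go wrong: slow C–H metalation of the doubly ortho-substituted, electron-rich aldehyde; interception of the rhodium carbene by the free phenol (O-alkylation); decarbonylation of the acyl rhodium; or incomplete dehydrative closure. The fallback is a Claisen condensation and cyclodehydration that sets out from 6 and comes back at 15. Aldehyde 6 with MeMgBr (2.5 equiv, THF, 0 °C) should give 1-[3,6-bis(benzyloxy)-2-hydroxyphenyl]ethanol F1, which MnO2 (CH2Cl2, rt) should oxidise to 1-[3,6-bis(benzyloxy)-2-hydroxyphenyl]ethanone F2. The dianion of F2 (LiN(SiMe3)2, 3.3 equiv, THF, −78 to 0 °C) is then acylated by ester 12 to give diketone 14, here isolated. TsOH·H2O in toluene at 80 °C should close 14 through O1–C2 to chromone 15.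

2. Step 9. What may go wrong: poor facial selectivity at C2, slow hydride transfer to the electron-rich vinylogous ester next to the 5-benzyloxy group, or over-reduction at C4 after premature cleavage of the enol ether. The fallback is reduction without asymmetric induction followed by resolution with recycling; it sets out from 15 and comes back at 17. LiBH(s-Bu)3 (THF, −78 °C) should reduce 15 in the 1,4 sense to racemic 5,8-bis(benzyloxy)-2-[(Z)-heptadec-12-en-1-yl]chroman-4-one F3. Preparative chromatography on a chiral stationary phase should separate 17 from (S)-5,8-bis(benzyloxy)-2-[(Z)-heptadec-12-en-1-yl]chroman-4-one F4. F4 is returned to F3 with DBU in toluene, which racemises C2 by reversible retro-oxa-Michael opening to (2E,15Z)-1-[3,6-bis(benzyloxy)-2-hydroxyphenyl]icosa-2,15-dien-1-one F5 and reclosure.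

3. Step 3. What may go wrong: low conversion at the crowded ortho position between O1 and the benzyloxy group, or condensation of salicyl alcohol 5 with unreacted phenol to diarylmethanes. The fallback is a directed ortho-metalation that sets out from 4 and comes back at 6. Phenol 4 with MOMCl and i-Pr2NEt (CH2Cl2) should give 1,4-bis(benzyloxy)-2-(methoxymethoxy)benzene F6. n-BuLi/TMEDA (THF, −78 to −20 °C) should lithiate the position flanked by the methoxymethoxy and benzyloxy groups, and DMF then gives 3,6-bis(benzyloxy)-2-(methoxymethoxy)benzaldehyde F7. HCl in MeOH at rt should remove the methoxymethyl group and give 6.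

**Further compounds**
F1 | step 8 | 1-[3,6-bis(benzyloxy)-2-hydroxyphenyl]ethanol (racemic) | CC(O)c1c(O)c(OCc2ccccc2)ccc1OCc1ccccc1
F2 | step 8 | 1-[3,6-bis(benzyloxy)-2-hydroxyphenyl]ethanone | CC(=O)c1c(O)c(OCc2ccccc2)ccc1OCc1ccccc1
F3 | step 9 | racemic 5,8-bis(benzyloxy)-2-[(Z)-heptadec-12-en-1-yl]chroman-4-one | CCCC/C=C\CCCCCCCCCCCC1CC(=O)c2c(OCc3ccccc3)ccc(OCc3ccccc3)c2O1
F4 | step 9 | (S)-5,8-bis(benzyloxy)-2-[(Z)-heptadec-12-en-1-yl]chroman-4-one | CCCC/C=C\CCCCCCCCCCC[C@H]1CC(=O)c2c(OCc3ccccc3)ccc(OCc3ccccc3)c2O1
F5 | step 9 | (2E,15Z)-1-[3,6-bis(benzyloxy)-2-hydroxyphenyl]icosa-2,15-dien-1-one | CCCC/C=C\CCCCCCCCCCC/C=C/C(=O)c1c(O)c(OCc2ccccc2)ccc1OCc1ccccc1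
F6 | step 3 | 1,4-bis(benzyloxy)-2-(methoxymethoxy)benzene | COCOc1cc(OCc2ccccc2)ccc1OCc1ccccc1
F7 | step 3 | 3,6-bis(benzyloxy)-2-(methoxymethoxy)benzaldehyde | COCOc1c(C=O)c(OCc2ccccc2)ccc1OCc1ccccc1
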